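**Plan**
- Retrosynthesis: the O6–CH3 ether is cleaved last. The saturated chain goes back to an E-C4'=C5' alkene, which is cut at C5'–C6' into an E-iodoalkene and an (R)-citronellyl zinc reagent. The iodoalkene (C4'–CH3 bond) goes back to a terminal alkyne made from an acetyl group. The chroman is cut at O1–C2 and C1'–C2' in one operation, to a 2-(3-methylbut-3-enyl)phenol and methyl vinyl ketone.
- Forward: the benzene ring comes from 2,5-dimethylhydroquinone. The pyran ring closes in the domino step, which also starts the chain (C1'–C5'). The chain is completed by carboalumination, Negishi coupling and hydrogenation.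
- Enabling feature: C2 is a fully substituted ether carbon between O1 and C1' and bears no hydrogen. The C1'–palladium alkyl formed on closing the pyran ring therefore cannot beta-eliminate and must insert the enone.
- Stereochemistry: C2 from the chiral bis(oxazoline) ligand on palladium; C8' from (R)-citronellol; C4' from iridium-catalysed asymmetric hydrogenation of a geometrically pure E-alkene.

Key step: step 5

Assumption: (S,S)-Bn-BOXAX is taken to select the same alkene face of 8 as of its ring-trimethylated analogue (the antipodal ligand serves otherwise), and L in step 11 is the enantiomer of 2-phenyl-7-[bis(2-methylphenyl)phosphanyloxy]-6,7-dihydro-5H-cyclopenta[b]pyridine that adds hydrogen to the Re face of C4'.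

**Route**

Step 1
Reactants: 1 2,5-dimethylhydroquinone; 2 methyl vinyl ketone
Product: 4 2-methoxy-2,5,8-trimethylchroman-6-ol (racemic), via ketone adduct 3 (not isolated)
Conditions: 1 (2 equiv), 2 (1 equiv, slow addition), HC(OMe)3, H2SO4 (cat.), MeOH, 0 °C to rt
Reagents that add atoms: trimethyl orthoformate, COC(OC)OC
Why: Acid-catalysed conjugate (Friedel–Crafts-type) alkylation of the hydroquinone by 2 at one of its two equivalent free positions gives 3, whose ketone is trapped by the neighbouring hydroxyl and methanol as the cyclic mixed ketal while the orthoformate removes water; the excess of 1 should hold back a second annulation at C7.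

Step 2
Reactants: 4 2-methoxy-2,5,8-trimethylchroman-6-ol
Product: 5 2,6-dimethoxy-2,5,8-trimethylchroman (racemic)
Conditions: MeI, K2CO3, acetone, reflux
Reagents that add atoms: iodomethane, CI
Why: Williamson etherification of the only free phenol under basic conditions that leave the acid-labile ketal untouched.

Step 3
Reactants: 5 2,6-dimethoxy-2,5,8-trimethylchroman
Product: 6 6-methoxy-2,5,8-trimethylchroman-2-ol (racemic lactol)
Conditions: 2 M HCl, acetone, rt
Reagents that add atoms: water, O
Why: Acid-catalysed ketal hydrolysis through the cyclic oxocarbenium ion; the aryl methyl ether is inert.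

Step 4
Reactants: 6 6-methoxy-2,5,8-trimethylchroman-2-ol
Product: 8 4-methoxy-3,6-dimethyl-2-(3-methylbut-3-en-1-yl)phenol, via open keto phenol 7 (not isolated)
Conditions: Ph3PCH3Br (3 equiv), KOt-Bu (3 equiv), THF, 0 °C to reflux; aq NH4Cl
Reagents that add atoms: methyltriphenylphosphonium bromide (as its ylide), C[P+](c1ccccc1)(c1ccccc1)c1ccccc1.[Br-]
Why: Wittig methylenation of the keto tautomer 7, which the lactol releases as its phenoxide under base (hence the excess ylide); no stereochemistry is involved.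

Step 5
Reactants: 8 4-methoxy-3,6-dimethyl-2-(3-methylbut-3-en-1-yl)phenol; 2 methyl vinyl ketone
Product: 9 (3E)-5-[(2S)-6-methoxy-2,5,8-trimethylchroman-2-yl]pent-3-en-2-one
Conditions: Pd(OCOCF3)2 (10 mol %), (S,S)-Bn-BOXAX (40 mol %), p-benzoquinone (4 equiv), 2 (5 equiv), CH2Cl2, rt, 3–4 d
Reagents that add atoms: none
Why: Divalent palladium carrying the bis(oxazoline) ligand binds the 1,1-disubstituted alkene of 8 and the phenol oxygen adds to the internal carbon (Wacker-type oxypalladation), forming O1–C2 and closing the pyran ring in a 6-exo-trig mode; the C1'–palladium alkyl then carbopalladates methyl vinyl ketone (C1'–C2'), beta-hydride elimination releases the E-enone, and zerovalent palladium is reoxidised by p-benzoquinone. The closest known reaction type is the enantioselective domino Wacker–Heck reaction of 2-(3-methylbut-3-enyl)phenols with acrylates and enones under Pd(OCOCF3)2 and BOXAX ligands. The only new stereocentre, C2, is fixed in the oxypalladation by the enantioface selection that the axially chiral ligand imposes on the coordinated alkene; the product has the spatial arrangement of the target and is S only because the unsaturated chain outranks C3. The step needs 6-exo over 7-endo closure, which the 1,1-disubstitution secures by directing oxygen to the more substituted carbon, and it needs the alkylpalladium to wait for the enone, which the hydrogen-free C2 next to C1' secures by excluding beta-hydride elimination. The methyl ether blocks the second hydroxyl of the hydroquinone, so the oxidant cannot convert the arene into a quinone.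

Step 6
Reactants: 9 (3E)-5-[(2S)-6-methoxy-2,5,8-trimethylchroman-2-yl]pent-3-en-2-one
Product: 10 5-[(2R)-6-methoxy-2,5,8-trimethylchroman-2-yl]pentan-2-one
Conditions: H2 (1 atm), 10% Pd/C, EtOAc, rt
Reagents that add atoms: none
Why: Heterogeneous catalytic hydrogenation saturates the conjugated C2'=C3' bond chemoselectively, the ketone, arene and ethers being inert at 1 atm; C2 is untouched (its descriptor becomes R by priority change only).

Step 7
Reactants: 10 5-[(2R)-6-methoxy-2,5,8-trimethylchroman-2-yl]pentan-2-one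
Product: 12 (2R)-6-methoxy-2,5,8-trimethyl-2-(pent-4-yn-1-yl)chroman, via enol phosphate 11 (not isolated)
Conditions: LiN(i-Pr)2 (1.1 equiv), THF, −78 °C; ClP(O)(OEt)2, −78 °C to rt; LiN(i-Pr)2 (2.3 equiv), −78 °C to rt; aq NH4Cl
Reagents that add atoms: none
Why: Methyl ketone to terminal alkyne conversion by kinetic enolisation at the methyl group, O-phosphorylation and base-induced elimination of diethyl phosphate from the 1-alken-2-yl phosphate (Negishi alkyne synthesis); the former methyl carbon becomes C5'.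

Step 8
Reactants: 12 (2R)-6-methoxy-2,5,8-trimethyl-2-(pent-4-yn-1-yl)chroman
Product: 14 (2R)-2-[(4E)-5-iodo-4-methylpent-4-en-1-yl]-6-methoxy-2,5,8-trimethylchroman, via alkenylalane 13 (not isolated)
Conditions: Me3Al (2.5 equiv), Cp2ZrCl2 (0.3 equiv), CH2Cl2, 0 °C to rt; then I2, THF, −30 to 0 °C
Reagents that add atoms: trimethylaluminium, C[Al](C)C; iodine, II
Why: Zirconium-catalysed carboalumination (Negishi) adds CH3 and Al syn across the alkyne with CH3 at the internal carbon C4', and iodinolysis of the C–Al bond with retention gives the E-iodoalkene as one geometric isomer, which an olefination of ketone 10 with an unstabilised ylide could not guarantee.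

Step 9
Reactants: 15 (R)-citronellol
Product: 16 (R)-citronellyl iodide, (6R)-8-iodo-2,6-dimethyloct-2-ene
Conditions: I2, PPh3, imidazole, CH2Cl2, 0 °C to rt
Reagents that add atoms: iodine, II
Why: Appel-type iodination of the primary alcohol; the stereocentre (later C8') is remote and not touched.

Step 10
Reactants: 14 (2R)-2-[(4E)-5-iodo-4-methylpent-4-en-1-yl]-6-methoxy-2,5,8-trimethylchroman; 16 (R)-citronellyl iodide
Product: 18 (2R)-6-methoxy-2,5,8-trimethyl-2-[(4E,8R)-4,8,12-trimethyltrideca-4,11-dien-1-yl]chroman, via citronellylzinc iodide 17 (not isolated)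
Conditions: 16, Zn dust (activated with BrCH2CH2Br and Me3SiCl), LiCl, THF, 40 °C; then 14, PdCl2(dppf) (3 mol %), THF, 50 °C
Reagents that add atoms: none
Why: LiCl-assisted insertion of zinc into the primary C–I bond followed by Negishi alkenyl–alkyl cross-coupling forms C5'–C6' with retention of the E geometry, the dppf ligand suppressing beta-hydride elimination of the alkylpalladium.

Step 11
Reactants: 18 (2R)-6-methoxy-2,5,8-trimethyl-2-[(4E,8R)-4,8,12-trimethyltrideca-4,11-dien-1-yl]chroman
Product: 19 (2R)-6-methoxy-2,5,8-trimethyl-2-[(4R,8R)-4,8,12-trimethyltridecyl]chroman (beta-tocopherol methyl ether)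
Conditions: [Ir(cod)(L)]B(ArF)4 (1 mol %, ArF = 3,5-bis(trifluoromethyl)phenyl), H2 (50 bar), CH2Cl2, rt
Reagents that add atoms: none
Why: Iridium-catalysed asymmetric hydrogenation of unfunctionalised trisubstituted alkenes with a chiral P,N ligand delivers hydrogen to the Re face of C4' of the E-alkene under catalyst control, giving 4'R, while the isopropylidene group is saturated without a new stereocentre and C2 and C8' are not affected.

Step 12
Reactants: 19 (2R)-6-methoxy-2,5,8-trimethyl-2-[(4R,8R)-4,8,12-trimethyltridecyl]chroman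
Product: 20 beta-tocopherol, (2R)-2,5,8-trimethyl-2-[(4R,8R)-4,8,12-trimethyltridecyl]chroman-6-ol
Conditions: NaSEt (5 equiv), DMF, 140 °C, argon; then 1 M HCl
Reagents that add atoms: none
Why: SN2 attack of ethanethiolate on the O-methyl carbon frees the phenol without acid, so the tertiary O1–C2 ether and its stereocentre cannot ionise; air is excluded because the phenoxide is prone to oxidation.

**Compound list**
1 | 2,5-dimethylhydroquinone (2,5-dimethylbenzene-1,4-diol) | Cc1cc(O)c(C)cc1O | starting material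
2 | methyl vinyl ketone (but-3-en-2-one) | CC(=O)C=C | starting material
3 | 4-(2,5-dihydroxy-3,6-dimethylphenyl)butan-2-one (not isolated) | CC(=O)CCc1c(O)c(C)cc(O)c1C | intermediate
4 | 2-methoxy-2,5,8-trimethylchroman-6-ol (racemic) | COC1(C)CCc2c(C)c(O)cc(C)c2O1 | intermediate
5 | 2,6-dimethoxy-2,5,8-trimethylchroman (racemic) | COC1(C)CCc2c(C)c(OC)cc(C)c2O1 | intermediate
6 | 6-methoxy-2,5,8-trimethylchroman-2-ol (racemic lactol) | CC1(O)CCc2c(C)c(OC)cc(C)c2O1 | intermediate
7 | 4-(2-hydroxy-5-methoxy-3,6-dimethylphenyl)butan-2-one (open form of 6, not isolated) | CC(=O)CCc1c(O)c(C)cc(OC)c1C | intermediate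
8 | 4-methoxy-3,6-dimethyl-2-(3-methylbut-3-en-1-yl)phenol | COc1cc(C)c(O)c(CCC(C)=C)c1C | intermediate
9 | (3E)-5-[(2S)-6-methoxy-2,5,8-trimethylchroman-2-yl]pent-3-en-2-one | Cc1cc(OC)c(C)c2c1O[C@](C)(C/C=C/C(C)=O)CC2 | intermediate
10 | 5-[(2R)-6-methoxy-2,5,8-trimethylchroman-2-yl]pentan-2-one | Cc1cc(OC)c(C)c2c1O[C@](C)(CCCC(C)=O)CC2 | intermediate
11 | diethyl 5-[(2R)-6-methoxy-2,5,8-trimethylchroman-2-yl]pent-1-en-2-yl phosphate (not isolated) | Cc1cc(OC)c(C)c2c1O[C@](C)(CCCC(=C)OP(=O)(OCC)OCC)CC2 | intermediate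
12 | (2R)-6-methoxy-2,5,8-trimethyl-2-(pent-4-yn-1-yl)chroman | Cc1cc(OC)c(C)c2c1O[C@](C)(CCCC#C)CC2 | intermediate
13 | [(1E)-5-[(2R)-6-methoxy-2,5,8-trimethylchroman-2-yl]-2-methylpent-1-en-1-yl]dimethylalane (not isolated) | Cc1cc(OC)c(C)c2c1O[C@](C)(CCC/C(C)=C/[Al](C)C)CC2 | intermediate
14 | (2R)-2-[(4E)-5-iodo-4-methylpent-4-en-1-yl]-6-methoxy-2,5,8-trimethylchroman | Cc1cc(OC)c(C)c2c1O[C@](C)(CCC/C(C)=C/I)CC2 | intermediate
15 | (R)-citronellol, (3R)-3,7-dimethyloct-6-en-1-ol | OCC[C@H](C)CCC=C(C)C | starting material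
16 | (R)-citronellyl iodide, (6R)-8-iodo-2,6-dimethyloct-2-ene | ICC[C@H](C)CCC=C(C)C | intermediate
17 | [(3R)-3,7-dimethyloct-6-en-1-yl]zinc iodide (not isolated) | I[Zn]CC[C@H](C)CCC=C(C)C | intermediate
18 | (2R)-6-methoxy-2,5,8-trimethyl-2-[(4E,8R)-4,8,12-trimethyltrideca-4,11-dien-1-yl]chroman | Cc1cc(OC)c(C)c2c1O[C@](C)(CCC/C(C)=C/CC[C@H](C)CCC=C(C)C)CC2 | intermediate
19 | (2R)-6-methoxy-2,5,8-trimethyl-2-[(4R,8R)-4,8,12-trimethyltridecyl]chroman | Cc1cc(OC)c(C)c2c1O[C@](C)(CCC[C@H](C)CCC[C@H](C)CCCC(C)C)CC2 | intermediate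
20 | beta-tocopherol, (2R)-2,5,8-trimethyl-2-[(4R,8R)-4,8,12-trimethyltridecyl]chroman-6-ol | Cc1cc(O)c(C)c2c1O[C@](C)(CCC[C@H](C)CCC[C@H](C)CCCC(C)C)CC2 | target

**Step count**
Total: 12 steps. Longest linear sequence: 11 steps (steps 1–8 and 10–12, from 1 to 20); step 9 is the one-step side branch.

**Steps most likely to fail**

Step 5. The risk is insufficient enantiofacial discrimination in the oxypalladation, or loss of the catalyst as palladium metal before the slow insertion of the enone. The fallback sets out from lactol 6 and rejoins at 9; it closes the ring without palladium and obtains C2 by resolution. Horner–Wadsworth–Emmons reaction of 6 with trimethyl phosphonoacetate and NaOMe (MeOH/THF), followed in the same flask by oxa-Michael closure of the phenoxide, should give racemic methyl (6-methoxy-2,5,8-trimethylchroman-2-yl)acetate F1. Saponification (NaOH, aq MeOH) gives the racemic (6-methoxy-2,5,8-trimethylchroman-2-yl)acetic acid F2. Crystallisation of its 1-phenylethylammonium salt, with the amine enantiomer chosen so that the salt of the S acid is the less soluble one, gives [(2S)-6-methoxy-2,5,8-trimethylchroman-2-yl]acetic acid F3. LiAlH4 in THF reduces it to 2-[(2S)-6-methoxy-2,5,8-trimethylchroman-2-yl]ethanol F4, and Swern oxidation gives [(2S)-6-methoxy-2,5,8-trimethylchroman-2-yl]acetaldehyde F5. Wittig reaction with 1-(triphenylphosphoranylidene)propan-2-one in toluene at 80 °C then gives E-enone 9.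

Step 7. The risk is enolisation toward C3' instead of the methyl group, and base-induced migration of the triple bond, so that internal alkyne or allene accompanies 12. The fallback sets out from 9 and rejoins at 18; it keeps the C2'=C3' bond as a regiochemical control element, since in the enone the methyl group is the only alpha' position. LiN(i-Pr)2 and ClP(O)(OEt)2 at −78 °C give diethyl (3E)-5-[(2S)-6-methoxy-2,5,8-trimethylchroman-2-yl]penta-1,3-dien-2-yl phosphate F6 (not isolated). Further LiN(i-Pr)2 gives (2S)-6-methoxy-2,5,8-trimethyl-2-[(2E)-pent-2-en-4-yn-1-yl]chroman F7. Me3Al with Cp2ZrCl2 gives [(1E,3E)-5-[(2S)-6-methoxy-2,5,8-trimethylchroman-2-yl]-2-methylpenta-1,3-dien-1-yl]dimethylalane F8 (not isolated), and I2 gives (2S)-2-[(2E,4E)-5-iodo-4-methylpenta-2,4-dien-1-yl]-6-methoxy-2,5,8-trimethylchroman F9. Negishi coupling with 17 under PdCl2(dppf) gives (2S)-6-methoxy-2,5,8-trimethyl-2-[(2E,4E,8R)-4,8,12-trimethyltrideca-2,4,11-trien-1-yl]chroman F10. Diimide (2-nitrobenzenesulfonylhydrazide, Et3N, CH2Cl2, rt) should then reduce only the 1,2-disubstituted C2'=C3' bond and leave the two trisubstituted alkenes, giving 18.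

Step 11. The risk is weak facial discrimination at C4', whose methyl and methylene substituents differ little, or incomplete saturation of the two alkenes. The fallback sets out from 9 (side chain from 16) and rejoins at 19; it sets C4' by reagent-controlled ketone reduction and stereospecific substitution instead of hydrogenation.
- Chroman part: CBS reduction of 9 with the (S)-methyl oxazaborolidine and catecholborane (toluene, −78 °C) should give (2R,3E)-5-[(2S)-6-methoxy-2,5,8-trimethylchroman-2-yl]pent-3-en-2-ol F11. Hydrogenation (H2, PtO2, EtOAc) gives (2R)-5-[(2R)-6-methoxy-2,5,8-trimethylchroman-2-yl]pentan-2-ol F12, and TsCl in pyridine gives (2R)-5-[(2R)-6-methoxy-2,5,8-trimethylchroman-2-yl]pentan-2-yl 4-methylbenzenesulfonate F13.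
- C5'–C13' unit: Mg converts 16 into [(3R)-3,7-dimethyloct-6-en-1-yl]magnesium iodide F14 (not isolated), and paraformaldehyde gives (4R)-4,8-dimethylnon-7-en-1-ol F15. CBr4/PPh3 gives (6R)-9-bromo-2,6-dimethylnon-2-ene F16, and Mg in THF gives [(4R)-4,8-dimethylnon-7-en-1-yl]magnesium bromide F17 (not isolated).
- Coupling: copper-catalysed alkyl–alkyl coupling of F13 with F17 (CuI, TMEDA, LiOMe, THF, 0 °C) is an SN2 displacement with inversion at C4'. It should give (2R)-6-methoxy-2,5,8-trimethyl-2-[(4R,8S)-4,8,12-trimethyltridec-11-en-1-yl]chroman F18, in which 8S reflects a priority change only. H2 over Pd/C then gives 19.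

**Further compounds**
F1 | step 5 | methyl (6-methoxy-2,5,8-trimethylchroman-2-yl)acetate (racemic) | COC(=O)CC1(C)CCc2c(C)c(OC)cc(C)c2O1
F2 | step 5 | (6-methoxy-2,5,8-trimethylchroman-2-yl)acetic acid (racemic) | OC(=O)CC1(C)CCc2c(C)c(OC)cc(C)c2O1
F3 | step 5 | [(2S)-6-methoxy-2,5,8-trimethylchroman-2-yl]acetic acid | Cc1cc(OC)c(C)c2c1O[C@](C)(CC(O)=O)CC2
F4 | step 5 | 2-[(2S)-6-methoxy-2,5,8-trimethylchroman-2-yl]ethanol | Cc1cc(OC)c(C)c2c1O[C@](C)(CCO)CC2
F5 | step 5 | [(2S)-6-methoxy-2,5,8-trimethylchroman-2-yl]acetaldehyde | Cc1cc(OC)c(C)c2c1O[C@](C)(CC=O)CC2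
F6 | step 7 | diethyl (3E)-5-[(2S)-6-methoxy-2,5,8-trimethylchroman-2-yl]penta-1,3-dien-2-yl phosphate | Cc1cc(OC)c(C)c2c1O[C@](C)(C/C=C/C(=C)OP(=O)(OCC)OCC)CC2
F7 | step 7 | (2S)-6-methoxy-2,5,8-trimethyl-2-[(2E)-pent-2-en-4-yn-1-yl]chroman | Cc1cc(OC)c(C)c2c1O[C@](C)(C/C=C/C#C)CC2
F8 | step 7 | [(1E,3E)-5-[(2S)-6-methoxy-2,5,8-trimethylchroman-2-yl]-2-methylpenta-1,3-dien-1-yl]dimethylalane | Cc1cc(OC)c(C)c2c1O[C@](C)(C/C=C/C(C)=C/[Al](C)C)CC2
F9 | step 7 | (2S)-2-[(2E,4E)-5-iodo-4-methylpenta-2,4-dien-1-yl]-6-methoxy-2,5,8-trimethylchroman | Cc1cc(OC)c(C)c2c1O[C@](C)(C/C=C/C(C)=C/I)CC2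
F10 | step 7 | (2S)-6-methoxy-2,5,8-trimethyl-2-[(2E,4E,8R)-4,8,12-trimethyltrideca-2,4,11-trien-1-yl]chroman | Cc1cc(OC)c(C)c2c1O[C@](C)(C/C=C/C(C)=C/CC[C@H](C)CCC=C(C)C)CC2
F11 | step 11 | (2R,3E)-5-[(2S)-6-methoxy-2,5,8-trimethylchroman-2-yl]pent-3-en-2-ol | Cc1cc(OC)c(C)c2c1O[C@](C)(C/C=C/[C@@H](C)O)CC2
F12 | step 11 | (2R)-5-[(2R)-6-methoxy-2,5,8-trimethylchroman-2-yl]pentan-2-ol | Cc1cc(OC)c(C)c2c1O[C@](C)(CCC[C@@H](C)O)CC2
F13 | step 11 | (2R)-5-[(2R)-6-methoxy-2,5,8-trimethylchroman-2-yl]pentan-2-yl 4-methylbenzenesulfonate | Cc1cc(OC)c(C)c2c1O[C@](C)(CCC[C@@H](C)OS(=O)(=O)c3ccc(C)cc3)CC2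
F14 | step 11 | [(3R)-3,7-dimethyloct-6-en-1-yl]magnesium iodide | I[Mg]CC[C@H](C)CCC=C(C)C
F15 | step 11 | (4R)-4,8-dimethylnon-7-en-1-ol | OCCC[C@H](C)CCC=C(C)C
F16 | step 11 | (6R)-9-bromo-2,6-dimethylnon-2-ene | BrCCC[C@H](C)CCC=C(C)C
F17 | step 11 | [(4R)-4,8-dimethylnon-7-en-1-yl]magnesium bromide | Br[Mg]CCC[C@H](C)CCC=C(C)C
F18 | step 11 | (2R)-6-methoxy-2,5,8-trimethyl-2-[(4R,8S)-4,8,12-trimethyltridec-11-en-1-yl]chroman | Cc1cc(OC)c(C)c2c1O[C@](C)(CCC[C@H](C)CCC[C@H](C)CCC=C(C)C)CC2
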